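**Plan**

- Retrosynthetic cuts: the endo C2–Br goes back to a C2 carbonyl; then C2–C3 and O7–C4 of the 7-oxabicyclo[2.2.1]heptane are cut together (Prins); then the C4–chain bond (B-alkyl Suzuki); then the CMe2–CH2 bond of the bromocyclohexane (bromonium cyclisation).
- Enabling feature: O7 on C1 lies 1,4 across the C1–C6 carbocycle from the fully substituted C4, and C3 is a bare CH2. An exocyclic methylene on C4 can therefore attack a C2 carbonyl and leave a tertiary C4 cation facing the C1 oxygen.
- Forward order: bromocyclohexyl methyl ketone (one cascade), enol triflate, Suzuki union with a glycidol-derived borane, open-chain silyloxy aldehyde, Prins closure of carbocycle and ether bridge at once, then C2 is finished (oxidation, alkenyl bromide, diimide).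
- Stereochemistry: C4' by Shi epoxidation, carried through a bromonium ion; C1' relayed in the same cascade; C1 bought as (S)-2-methylglycidol; C4 forced by the bridge; C2 by exo-face hydrogen delivery.

Key step: step 14

Remark: (S)-2-methylglycidol and the D-fructose-derived Shi ketone are taken as commercial. Compounds 3–7 are mixtures at the silyloxy carbinol carbon, which becomes the ketone carbon in step 7. Compounds 17 and 18 may be either C2 epimer, since C2 is oxidised in step 15.

**Route**

Step 1
Reactants: 1 6-methylhept-5-en-2-one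
Product: 2 7-methyl-3-methylideneoct-6-en-2-one
Conditions: (CH2O)n, i-Pr2NH·TFA, TFA (cat.), THF, reflux
Reagents that add atoms: paraformaldehyde (as formaldehyde), C=O
Why: Mannich-type α-methylenation of a ketone, in which the more substituted enol reacts, so the α-CH2 and not the CH3 is methylenated.

Step 2
Reactants: 2 7-methyl-3-methylideneoct-6-en-2-one
Product: 3 7-methyl-3-methylideneoct-6-en-2-ol (racemic)
Conditions: NaBH4, CeCl3·7H2O, MeOH, −40 °C
Reagents that add atoms: none
Why: Luche 1,2-reduction of the enone; the carbinol configuration is irrelevant because this carbon becomes a ketone in step 7.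

Step 3
Reactants: 3 7-methyl-3-methylideneoct-6-en-2-ol
Product: 4 tert-butyldimethyl[(7-methyl-3-methylideneoct-6-en-2-yl)oxy]silane
Conditions: TBSCl, imidazole, DMF, rt
Reagents that add atoms: tert-butyldimethylsilyl chloride, CC(C)(C)[Si](C)(C)Cl
Why: standard silylation, which masks the only hydroxyl so that the hydroxyl made in step 5 can be activated alone.

Step 4
Reactants: 4 tert-butyldimethyl[(7-methyl-3-methylideneoct-6-en-2-yl)oxy]silane
Product: 5 tert-butyl({5-[(2R)-3,3-dimethyloxiran-2-yl]-3-methylidenepentan-2-yl}oxy)dimethylsilane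
Conditions: D-fructose-derived Shi ketone (30 mol %), Oxone, K2CO3, Bu4NHSO4, MeCN/dimethoxymethane/aq. buffer pH 10.5, 0 °C
Reagents that add atoms: Oxone (potassium peroxymonosulfate), [K+].[O-]S(=O)(=O)OO
Why: Shi asymmetric epoxidation, in which the chiral dioxirane attacks the electron-rich trisubstituted alkene through the spiro transition state to give the (R)-epoxide and leaves the deactivated 1,1-disubstituted allylic ether alkene.

Step 5
Reactants: 5 tert-butyl({5-[(2R)-3,3-dimethyloxiran-2-yl]-3-methylidenepentan-2-yl}oxy)dimethylsilane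
Product: 6 (3R)-2-bromo-7-[(tert-butyldimethylsilyl)oxy]-2-methyl-6-methylideneoctan-3-ol
Conditions: LiBr, AcOH, THF, 0 °C → rt
Reagents that add atoms: lithium bromide, [Li+].[Br-]
Why: acid-assisted epoxide opening by bromide at the tertiary carbon leaves the C–O stereocentre untouched, and the regioisomeric bromohydrin (bromide at the secondary carbon with inversion) would converge on the same compound 7 in step 6.

Step 6
Reactants: 6 (3R)-2-bromo-7-[(tert-butyldimethylsilyl)oxy]-2-methyl-6-methylideneoctan-3-ol
Product: 7 {[(6S)-6-bromo-7-chloro-7-methyl-3-methylideneoctan-2-yl]oxy}(tert-butyl)dimethylsilane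
Conditions: Ph3P, N-chlorosuccinimide, CH2Cl2, −20 °C → rt
Reagents that add atoms: N-chlorosuccinimide, O=C1CCC(=O)N1Cl
Why: Appel-type activation of the hydroxyl is followed by anti participation of the neighbouring bromine and chloride attack at the tertiary carbon of the bromonium ion (1,2-bromine shift), which inverts the carbinol carbon to the (S)-bromide next to a tertiary chloride.

Step 7
Reactants: 7 {[(6S)-6-bromo-7-chloro-7-methyl-3-methylideneoctan-2-yl]oxy}(tert-butyl)dimethylsilane
Product: 8 1-[(1S,4S)-4-bromo-3,3-dimethylcyclohexyl]ethan-1-one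
Conditions: (CF3)2CHOH, 2,6-di-tert-butyl-4-methylpyridine, 0 °C → rt; aq. NaHCO3 work-up
Reagents that add atoms: none
Why: Proposed new method: ionisation of the tertiary chloride in HFIP with anti participation of the secondary bromine gives the enantiopure bromonium ion (closest known type: enantiospecific solvolytic cyclisation of vicinal bromochlorides), the methylene carbon of the 1,1-disubstituted alkene opens it at the tertiary carbon through a chair with Br equatorial, and the tertiary ring cation is quenched by a 1,2-hydride shift from the adjacent silyloxy carbon followed by loss of the silyl group (closest known types: halonium-induced semipinacol rearrangement of allylic alcohols and Prins–pinacol cascades); the hydride should enter the axial lobe because this leaves the acetyl group equatorial in the chair just formed (the other lobe would push it syn-axial to the axial 3-methyl), which sets C1 trans to Br before the ring can invert, and hydride should migrate rather than methyl because it gives the more substituted silyloxocarbenium ion.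

Step 8
Reactants: 8 1-[(1S,4S)-4-bromo-3,3-dimethylcyclohexyl]ethan-1-one
Product: 9 1-[(1S,4S)-4-bromo-3,3-dimethylcyclohexyl]ethenyl trifluoromethanesulfonate
Conditions: KHMDS, PhNTf2, THF, −78 °C
Reagents that add atoms: N-phenylbis(trifluoromethanesulfonimide), O=S(=O)(N(c1ccccc1)S(=O)(=O)C(F)(F)F)C(F)(F)F
Why: kinetic deprotonation of the methyl group and O-triflation at −78 °C give the terminal enol triflate without enolising towards the ring methine, so C1 is not epimerised.

Step 9
Reactants: 10 [(2S)-2-methyloxiran-2-yl]methanol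
Product: 11 triethyl{[(2R)-2-methyloxiran-2-yl]methoxy}silane
Conditions: TESCl, imidazole, CH2Cl2, 0 °C
Reagents that add atoms: chlorotriethylsilane, CC[Si](Cl)(CC)CC
Why: standard silylation of the primary alcohol; the stereocentre is untouched (the descriptor changes only through CIP priorities).

Step 10
Reactants: 11 triethyl{[(2R)-2-methyloxiran-2-yl]methoxy}silane
Product: 12 (2R)-2-methyl-1-[(triethylsilyl)oxy]but-3-en-2-ol
Conditions: Me3S+ I−, n-BuLi, THF, −10 °C → rt
Reagents that add atoms: trimethylsulfonium iodide, C[S+](C)C.[I-]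
Why: dimethylsulfonium methylide opens the 2,2-disubstituted epoxide at CH2 and a second ylide equivalent induces elimination of dimethyl sulfide, giving the one-carbon-homologated allylic alcohol without touching the quaternary centre (any 1,4-silyl migration is harmless because both oxygens are silylated in step 11).

Step 11
Reactants: 12 (2R)-2-methyl-1-[(triethylsilyl)oxy]but-3-en-2-ol
Product: 13 (2R)-2-methyl-1,2-bis[(triethylsilyl)oxy]but-3-ene
Conditions: TESOTf, 2,6-lutidine, CH2Cl2, −78 °C → 0 °C
Reagents that add atoms: triethylsilyl trifluoromethanesulfonate, CC[Si](CC)(CC)OS(=O)(=O)C(F)(F)F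
Why: silyl triflate silylation of a hindered tertiary alcohol, which installs the oxygen substituent that is transferred in the key step.

Step 12
Reactants: 13 (2R)-2-methyl-1,2-bis[(triethylsilyl)oxy]but-3-ene; 9 1-[(1S,4S)-4-bromo-3,3-dimethylcyclohexyl]ethenyl trifluoromethanesulfonate
Product: 15 (2R)-5-[(1S,4S)-4-bromo-3,3-dimethylcyclohexyl]-2-methyl-1,2-bis[(triethylsilyl)oxy]hex-5-ene, via alkylborane 14 (not isolated)
Conditions: 9-BBN, THF, rt; then 9, Pd(dppf)Cl2 (5 mol %), AsPh3, Cs2CO3, DMF/THF/H2O, rt
Reagents that add atoms: none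
Why: anti-Markovnikov hydroboration of the vinyl group and B-alkyl Suzuki–Miyaura coupling with the alkenyl triflate, since Pd(0) inserts into the C–OTf bond far faster than into the hindered secondary alkyl bromide.

Step 13
Reactants: 15 (2R)-5-[(1S,4S)-4-bromo-3,3-dimethylcyclohexyl]-2-methyl-1,2-bis[(triethylsilyl)oxy]hex-5-ene
Product: 16 (2R)-5-[(1S,4S)-4-bromo-3,3-dimethylcyclohexyl]-2-methyl-2-[(triethylsilyl)oxy]hex-5-enal
Conditions: (COCl)2, DMSO, CH2Cl2, −78 → −30 °C; Et3N, −78 °C → rt
Reagents that add atoms: none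
Why: under Swern conditions a primary triethylsilyl ether is cleaved by the chlorosulfonium salt and oxidised directly to the aldehyde, while the tertiary silyl ether cannot react.

Step 14
Reactants: 16 (2R)-5-[(1S,4S)-4-bromo-3,3-dimethylcyclohexyl]-2-methyl-2-[(triethylsilyl)oxy]hex-5-enal
Product: 18 (1R,4S)-4-[(1S,4S)-4-bromo-3,3-dimethylcyclohexyl]-1-methyl-7-oxabicyclo[2.2.1]heptan-2-ol, via triethylsilyl ether 17 (not isolated)
Conditions: TESOTf (20 mol %), 2,6-di-tert-butyl-4-methylpyridine (30 mol %), CH2Cl2, −78 °C; then TBAF, THF, 0 °C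
Reagents that add atoms: none
Why: The silyl triflate silylates the aldehyde oxygen to a silyloxocarbenium ion, the methylene carbon of the 1,1-disubstituted alkene attacks the carbonyl carbon (Markovnikov, chair transition state), the tertiary C4 cation is captured across the ring by the C1 silyl ether oxygen, and the oxonium ion passes Et3Si+ on to regenerate the catalyst; the closest known type is the Lewis-acid Prins (type II carbonyl-ene) cyclisation of 5-substituted hex-5-enals with termination by an oxygen nucleophile. The carbocycle closes 6-exo-trig at the carbonyl (endo with respect to the alkene), and the ether bridge closes as a five-membered oxolane ring onto the planar cation through the boat form. C4 can only bond on the face that carries the C1 oxygen, so its configuration follows from the glycidol-derived C1 centre, while the C2 carbinol centre may form as either epimer because it is oxidised in step 15. The step needs ether closure to outrun proton loss and 1,2-hydride shift from the cyclohexyl methine next to C4; the O-silylated, non-basic C2 oxygen (no internal base for an ene pathway), the hindered pyridine buffer, −78 °C and the intramolecular oxygen placed 1,4 to the cation should secure this. The secondary bromide is inert to catalytic silyl triflate at this temperature.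

Step 15
Reactants: 18 (1R,4S)-4-[(1S,4S)-4-bromo-3,3-dimethylcyclohexyl]-1-methyl-7-oxabicyclo[2.2.1]heptan-2-ol
Product: 19 (1R,4S)-4-[(1S,4S)-4-bromo-3,3-dimethylcyclohexyl]-1-methyl-7-oxabicyclo[2.2.1]heptan-2-one
Conditions: Dess–Martin periodinane, CH2Cl2, rt
Reagents that add atoms: none
Why: neutral Dess–Martin oxidation of the secondary alcohol merges both C2 epimers into one ketone without enolate or cation chemistry on the bicycle.

Step 16
Reactants: 19 (1R,4S)-4-[(1S,4S)-4-bromo-3,3-dimethylcyclohexyl]-1-methyl-7-oxabicyclo[2.2.1]heptan-2-one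
Product: 20 (1R,4R)-2-bromo-4-[(1S,4S)-4-bromo-3,3-dimethylcyclohexyl]-1-methyl-7-oxabicyclo[2.2.1]hept-2-ene
Conditions: (PhO)3P, Br2, Et3N, CH2Cl2, −60 °C → reflux
Reagents that add atoms: bromine, BrBr
Why: ketone-to-alkenyl-bromide conversion with the triphenyl phosphite–bromine reagent, in which only C3 carries α-hydrogens, so a single regioisomer can form.

Step 17
Reactants: 20 (1R,4R)-2-bromo-4-[(1S,4S)-4-bromo-3,3-dimethylcyclohexyl]-1-methyl-7-oxabicyclo[2.2.1]hept-2-ene
Product: 21 (1R,2R,4S)-2-bromo-4-[(1S,4S)-4-bromo-3,3-dimethylcyclohexyl]-1-methyl-7-oxabicyclo[2.2.1]heptane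
Conditions: 2-nitrobenzenesulfonohydrazide, Et3N, CH2Cl2, rt
Reagents that add atoms: none
Why: diimide transfers two hydrogens syn to the strained alkene from the exo face (the endo face is screened by the C5–C6 bridge), so the new C2–H is exo and bromine ends endo, anti to the oxygen bridge, and diimide does not reduce C–Br bonds.

**Compound list**

1 | 6-methylhept-5-en-2-one | CC(=O)CCC=C(C)C | starting material
2 | 7-methyl-3-methylideneoct-6-en-2-one | CC(=O)C(=C)CCC=C(C)C | intermediate
3 | 7-methyl-3-methylideneoct-6-en-2-ol (racemic) | CC(O)C(=C)CCC=C(C)C | intermediate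
4 | tert-butyldimethyl[(7-methyl-3-methylideneoct-6-en-2-yl)oxy]silane (racemic) | CC(O[Si](C)(C)C(C)(C)C)C(=C)CCC=C(C)C | intermediate
5 | tert-butyl({5-[(2R)-3,3-dimethyloxiran-2-yl]-3-methylidenepentan-2-yl}oxy)dimethylsilane (carbinol epimers) | CC(O[Si](C)(C)C(C)(C)C)C(=C)CC[C@H]1OC1(C)C | intermediate
6 | (3R)-2-bromo-7-[(tert-butyldimethylsilyl)oxy]-2-methyl-6-methylideneoctan-3-ol (C7 epimers) | CC(O[Si](C)(C)C(C)(C)C)C(=C)CC[C@@H](O)C(C)(C)Br | intermediate
7 | {[(6S)-6-bromo-7-chloro-7-methyl-3-methylideneoctan-2-yl]oxy}(tert-butyl)dimethylsilane (C2 epimers) | CC(O[Si](C)(C)C(C)(C)C)C(=C)CC[C@H](Br)C(C)(C)Cl | intermediate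
8 | 1-[(1S,4S)-4-bromo-3,3-dimethylcyclohexyl]ethan-1-one | CC1(C)C[C@@H](C(C)=O)CC[C@@H]1Br | intermediate
9 | 1-[(1S,4S)-4-bromo-3,3-dimethylcyclohexyl]ethenyl trifluoromethanesulfonate | CC1(C)C[C@@H](C(=C)OS(=O)(=O)C(F)(F)F)CC[C@@H]1Br | intermediate
10 | [(2S)-2-methyloxiran-2-yl]methanol ((S)-2-methylglycidol) | OC[C@@]1(C)CO1 | starting material
11 | triethyl{[(2R)-2-methyloxiran-2-yl]methoxy}silane | CC[Si](CC)(CC)OC[C@@]1(C)CO1 | intermediate
12 | (2R)-2-methyl-1-[(triethylsilyl)oxy]but-3-en-2-ol | CC[Si](CC)(CC)OC[C@@](O)(C)C=C | intermediate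
13 | (2R)-2-methyl-1,2-bis[(triethylsilyl)oxy]but-3-ene | CC[Si](CC)(CC)OC[C@@](O[Si](CC)(CC)CC)(C)C=C | intermediate
14 | 9-{(3R)-3-methyl-3,4-bis[(triethylsilyl)oxy]butyl}-9-borabicyclo[3.3.1]nonane | CC[Si](CC)(CC)OC[C@@](O[Si](CC)(CC)CC)(C)CCB1C2CCCC1CCC2 | intermediate
15 | (2R)-5-[(1S,4S)-4-bromo-3,3-dimethylcyclohexyl]-2-methyl-1,2-bis[(triethylsilyl)oxy]hex-5-ene | CC1(C)C[C@@H](C(=C)CC[C@@](C)(O[Si](CC)(CC)CC)CO[Si](CC)(CC)CC)CC[C@@H]1Br | intermediate
16 | (2R)-5-[(1S,4S)-4-bromo-3,3-dimethylcyclohexyl]-2-methyl-2-[(triethylsilyl)oxy]hex-5-enal | CC1(C)C[C@@H](C(=C)CC[C@@](C)(O[Si](CC)(CC)CC)C=O)CC[C@@H]1Br | intermediate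
17 | {[(1R,4S)-4-[(1S,4S)-4-bromo-3,3-dimethylcyclohexyl]-1-methyl-7-oxabicyclo[2.2.1]heptan-2-yl]oxy}triethylsilane (C2 epimers) | CC1(C)C[C@@H]([C@@]23CC[C@@](C)(O2)C(O[Si](CC)(CC)CC)C3)CC[C@@H]1Br | intermediate
18 | (1R,4S)-4-[(1S,4S)-4-bromo-3,3-dimethylcyclohexyl]-1-methyl-7-oxabicyclo[2.2.1]heptan-2-ol (C2 epimers) | CC1(C)C[C@@H]([C@@]23CC[C@@](C)(O2)C(O)C3)CC[C@@H]1Br | intermediate
19 | (1R,4S)-4-[(1S,4S)-4-bromo-3,3-dimethylcyclohexyl]-1-methyl-7-oxabicyclo[2.2.1]heptan-2-one | CC1(C)C[C@@H]([C@@]23CC[C@@](C)(O2)C(=O)C3)CC[C@@H]1Br | intermediate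
20 | (1R,4R)-2-bromo-4-[(1S,4S)-4-bromo-3,3-dimethylcyclohexyl]-1-methyl-7-oxabicyclo[2.2.1]hept-2-ene | CC1(C)C[C@@H]([C@@]23CC[C@@](C)(O2)C(Br)=C3)CC[C@@H]1Br | intermediate
21 | (1R,2R,4S)-2-bromo-4-[(1S,4S)-4-bromo-3,3-dimethylcyclohexyl]-1-methyl-7-oxabicyclo[2.2.1]heptane | CC1(C)C[C@@H]([C@@]23CC[C@@](C)(O2)[C@H](Br)C3)CC[C@@H]1Br | target

**Step count and risks**

Total steps: 17. Longest linear sequence: 14 (steps 1–8 and 12–17).

Steps most likely to fail:

1. Step 7 (Proposed new method). Processes that may go wrong: proton loss from the ring cation or methyl instead of hydride migration; hydride entering the other lobe, which gives the C1 epimer; halide return to the bromonium ion, which erodes enantiopurity. The fallback uses known chemistry, sets out from 1 and returns at 8. Kinetic enolisation of 1 (LDA, PhNTf2) would give 6-methylhepta-1,5-dien-2-yl trifluoromethanesulfonate F1, and Pd-catalysed Kumada coupling with Me3SiCH2MgCl would give trimethyl[(6-methyl-2-methylidenehept-5-en-1-yl)]silane F2. The operations of steps 4–6 would then give {4-[(2R)-3,3-dimethyloxiran-2-yl]-2-methylidenebutyl}trimethylsilane F3, (3R)-2-bromo-2-methyl-6-[(trimethylsilyl)methyl]hept-6-en-3-ol F4 and [(5S)-5-bromo-6-chloro-6-methyl-2-methylideneheptyl]trimethylsilane F5. Solvolysis in HFIP would end by loss of the silyl group (allylsilane termination) to give (4S)-4-bromo-3,3-dimethyl-1-methylidenecyclohexane F6. Hydroboration–oxidation (9-BBN; NaBO3) would give [(4S)-4-bromo-3,3-dimethylcyclohexyl]methanol F7. Dess–Martin oxidation, base equilibration (DBU) and chromatographic separation would give the trans aldehyde (1S,4S)-4-bromo-3,3-dimethylcyclohexane-1-carbaldehyde F8. MeMgBr addition would give 1-[(1S,4S)-4-bromo-3,3-dimethylcyclohexyl]ethan-1-ol F9, and a second Dess–Martin oxidation ketone 8. Here C1 would be set by equilibration and separation instead of by the hydride shift.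

2. Step 14. Processes that may go wrong: proton loss from the C4 cation, or a 1,2-hydride shift from the neighbouring cyclohexyl methine, before the oxygen closes. Either would destroy the C1' configuration or lead to an isomeric ether. The fallback sets out from 16 and returns at 18, and forms the two bonds in two known operations without a free cation. Iodoetherification (NIS, MeCN, 0 °C) would let the silyl ether oxygen open the iodonium ion at the tertiary carbon with loss of the silyl group, giving (2R)-5-[(1S,4S)-4-bromo-3,3-dimethylcyclohexyl]-5-(iodomethyl)-2-methyloxolane-2-carbaldehyde F10 as C5 epimers. A samarium Barbier cyclisation (SmI2, cat. NiI2, THF, 0 °C) would then join the iodomethyl carbon to the aldehyde carbon in the epimer that has both groups on the same face, giving 18. The other epimer cannot cyclise and would be removed.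

3. Step 16. Processes that may go wrong: a skeletal (Wagner–Meerwein) shift or opening of the oxygen bridge if the bromophosphonium adduct ionises at C2. The fallback sets out from 19 and returns at 20. Low-temperature enolisation and O-triflation (KHMDS, Comins' reagent, THF, −78 °C) would give (1R,4R)-4-[(1S,4S)-4-bromo-3,3-dimethylcyclohexyl]-1-methyl-7-oxabicyclo[2.2.1]hept-2-en-2-yl trifluoromethanesulfonate F11. Ruthenium-catalysed triflate–bromide exchange ([Cp*Ru(MeCN)3]OTf, LiBr) would then give 20.

**Further compounds**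

F1 | step 7 | 6-methylhepta-1,5-dien-2-yl trifluoromethanesulfonate | C=C(OS(=O)(=O)C(F)(F)F)CCC=C(C)C
F2 | step 7 | trimethyl[(6-methyl-2-methylidenehept-5-en-1-yl)]silane | C=C(C[Si](C)(C)C)CCC=C(C)C
F3 | step 7 | {4-[(2R)-3,3-dimethyloxiran-2-yl]-2-methylidenebutyl}trimethylsilane | C=C(C[Si](C)(C)C)CC[C@H]1OC1(C)C
F4 | step 7 | (3R)-2-bromo-2-methyl-6-[(trimethylsilyl)methyl]hept-6-en-3-ol | C=C(C[Si](C)(C)C)CC[C@@H](O)C(C)(C)Br
F5 | step 7 | [(5S)-5-bromo-6-chloro-6-methyl-2-methylideneheptyl]trimethylsilane | C=C(C[Si](C)(C)C)CC[C@H](Br)C(C)(C)Cl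
F6 | step 7 | (4S)-4-bromo-3,3-dimethyl-1-methylidenecyclohexane | CC1(C)CC(=C)CC[C@@H]1Br
F7 | step 7 | [(4S)-4-bromo-3,3-dimethylcyclohexyl]methanol (C1 epimers) | CC1(C)CC(CO)CC[C@@H]1Br
F8 | step 7 | (1S,4S)-4-bromo-3,3-dimethylcyclohexane-1-carbaldehyde | CC1(C)C[C@@H](C=O)CC[C@@H]1Br
F9 | step 7 | 1-[(1S,4S)-4-bromo-3,3-dimethylcyclohexyl]ethan-1-ol (carbinol epimers) | CC1(C)C[C@@H](C(C)O)CC[C@@H]1Br
F10 | step 14 | (2R)-5-[(1S,4S)-4-bromo-3,3-dimethylcyclohexyl]-5-(iodomethyl)-2-methyloxolane-2-carbaldehyde (C5 epimers) | CC1(C)C[C@@H](C2(CI)CC[C@](C)(C=O)O2)CC[C@@H]1Br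
F11 | step 16 | (1R,4R)-4-[(1S,4S)-4-bromo-3,3-dimethylcyclohexyl]-1-methyl-7-oxabicyclo[2.2.1]hept-2-en-2-yl trifluoromethanesulfonate | CC1(C)C[C@@H]([C@@]23CC[C@@](C)(O2)C(OS(=O)(=O)C(F)(F)F)=C3)CC[C@@H]1Br
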